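## Retrosynthetic overview

1. Target 23 ⇐ bis-enone 22 by one double CBS reduction (C9, C14). 22 ⇐ propargylic alcohol 21 by the key step, a gold-catalysed 1,2-shift of C1 from C9 to C10 that turns the six-membered ring into the seven-membered 2-methylene ketone.
2. 21 ⇐ lactol 17 by Felkin aldol with methyl isopropenyl ketone (C13–C17) and 12-O-acetylation.
3. 17 ⇐ γ-hydroxy enone 11 by Ueno–Stork bromoacetal radical cyclisation (C7–C11 bond, cis to O-6), then acetylide addition at C9.
4. 11 ⇐ quinone monoketal 3 by asymmetric conjugate vinylation, Ir-catalysed branched crotylation, RCM and Luche reduction/ketal hydrolysis; 3 ⇐ phenol.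
5. Ring order: six-membered carbocycle (from phenol) → cyclopentene (RCM) → temporary tetrahydrofuran tether ring (opened again in step 9) → seven-membered ring by expansion of the six-membered ring.

Conventions and assumption (one line): target numbering is used throughout (ring C1–C10, side chain C11–C17, C18 exo-methylene, C19 = 11-Me, C20 = 4-Me; β = face of H-1); the acetal/lactol carbon C12 and the CHBr carbon of 13 are inconsequential mixtures (left open in SMILES), and the C9 carbinol of 16–21 is drawn as the expected epimer although its configuration is lost in step 11.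

## Route

Step 1
Reactants: 1 phenol
Product: 3 4,4-dimethoxycyclohexa-2,5-dien-1-one, via 4-methoxyphenol 2 (not isolated)
Conditions: PhI(OAc)2 (2.2 equiv), MeOH, 0 → 23 °C
Reagents that add atoms: methanol CO
Why: Twofold hypervalent-iodine oxidative dearomatisation: para-methoxylation gives 2, which is oxidised again and trapped by methanol as the p-quinone monoketal; no stereocentre is formed.

Step 2
Reactants: 3 4,4-dimethoxycyclohexa-2,5-dien-1-one; 4 potassium vinyltrifluoroborate
Product: 5 (S)-4,4-dimethoxy-5-vinylcyclohex-2-en-1-one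
Conditions: [RhCl(C2H4)2]2 (2.5 mol%), chiral diene Ph-bod* (5.5 mol%, enantiomer that gives (S)-5), KOH (10 mol%), dioxane/H2O 10:1, 40 °C
Reagents that add atoms: none
Why: Rh(I)/chiral-diene asymmetric 1,4-addition (Hayashi–Miyaura type) desymmetrises the dienone; the ligand selects the enantiotopic alkene face and sets C1, and the hindered second β-carbon stops over-addition.

Step 3
Reactants: 5 (S)-4,4-dimethoxy-5-vinylcyclohex-2-en-1-one; 6 (E)-but-2-en-1-yl acetate
Product: 8 (5R,6R)-6-[(2S)-but-3-en-2-yl]-4,4-dimethoxy-5-vinylcyclohex-2-en-1-one, via lithium dienolate 7 (not isolated)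
Conditions: LiHMDS, THF, −78 °C; then 6, [Ir(cod)Cl]2 (2 mol%), Feringa-type phosphoramidite (4 mol%, n-PrNH2-activated, enantiomer that gives the (S)-allylic carbon), LiCl, THF, −78 → 0 °C
Reagents that add atoms: none
Why: Ir-catalysed branched-selective asymmetric allylic alkylation: only C5 can be enolised (cross-conjugated dienolate 7), attack at the substituted allyl terminus lets the catalyst set C4, and the enolate reacts anti to the C1 vinyl group to give the trans C1/C5 product, which is also the thermodynamic epimer.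

Step 4
Reactants: 8 (5R,6R)-6-[(2S)-but-3-en-2-yl]-4,4-dimethoxy-5-vinylcyclohex-2-en-1-one
Product: 9 (3S,3aR,7aR)-7,7-dimethoxy-3-methyl-3,3a,7,7a-tetrahydro-4H-inden-4-one (trans-fused)
Conditions: Grubbs II (3 mol%), CH2Cl2, 40 °C
Reagents that add atoms: none
Why: Ring-closing metathesis of the two monosubstituted alkenes closes the cyclopentene (C2=C3) with loss of ethene; the trans C1/C5 relationship becomes the trans ring fusion and the electron-poor enone alkene is inert.

Step 5
Reactants: 9 (3S,3aR,7aR)-7,7-dimethoxy-3-methyl-3,3a,7,7a-tetrahydro-4H-inden-4-one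
Product: 11 (1S,3aR,7R,7aR)-7-hydroxy-1-methyl-1,3a,7,7a-tetrahydro-4H-inden-4-one, via allylic alcohol ketal 10 (not isolated)
Conditions: NaBH4, CeCl3·7H2O, MeOH, −78 °C; then 1 M aq HCl, THF, 0 °C, 15 min
Reagents that add atoms: water O
Why: Luche 1,2-reduction with axial hydride delivery (anti to axial H-5, away from the 4α-methyl) gives the equatorial 6α-alcohol, and mild acid hydrolyses the now allylic dimethyl ketal to the γ-hydroxy enone (C9 ketone).

Step 6
Reactants: 11 (1S,3aR,7R,7aR)-7-hydroxy-1-methyl-1,3a,7,7a-tetrahydro-4H-inden-4-one; 12 ethyl prop-1-enyl ether (E/Z)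
Product: 13 bromoacetal of 11 (6-O–CH(OEt)–CHBr–CH3)
Conditions: 12 (3 equiv), NBS (1.5 equiv), CH2Cl2, −40 → 0 °C
Reagents that add atoms: N-bromosuccinimide O=C1CCC(=O)N1Br
Why: Bromoacetalisation (Ueno–Stork tether): the bromonium ion of the enol ether is captured by the 6-OH; the new acetal and bromide centres are inconsequential.

Step 7
Reactants: 13 bromoacetal of 11
Product: 14 tricyclic keto acetal (cis-fused 2-ethoxy-3-methyltetrahydrofuran across C6–C7; O-6 α, C7–C11 α, 11S, C9 ketone)
Conditions: Bu3SnH (1.3 equiv, slow addition), AIBN (0.1 equiv), PhH, 80 °C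
Reagents that add atoms: none
Why: Ueno–Stork 5-exo-trig radical cyclisation: the tether delivers C11 to C7 on the face of O-6 (cis ring fusion, axial attack on the enone) and the methyl takes the exo position (11S); the α-keto radical at C8 is reduced by the stannane.

Step 8
Reactants: 14 tricyclic keto acetal; 15 ethynylmagnesium bromide
Product: 17 lactol (9β-ethynyl-9α-hydroxy, C12 hemiacetal), via propargylic alcohol acetal 16 (not isolated)
Conditions: 15 (3 equiv), THF, −78 → 0 °C; then 2 M aq HCl/THF 1:4, 23 °C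
Reagents that add atoms: water O
Why: Acetylide 1,2-addition (equatorial attack, since axial C7–C11 blocks the α face) masks the ketone as the carbinol needed for ring expansion, and acid hydrolysis of the ethyl acetal gives the lactol; any 11-epimer can equilibrate to the exo-methyl lactol through the open hydroxy-aldehyde.

Step 9
Reactants: 17 lactol; 18 3-methylbut-3-en-2-one
Product: 20 aldol adduct (6α,9α,12-triol, 9β-ethynyl, side chain (11S,12S)-CH(CH3)–CH(OH)–CH2–CO–C(CH3)=CH2), via lithium enolate 19 (not isolated)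
Conditions: 18 (5 equiv), LDA (5 equiv), THF, −78 °C; add 17, −78 °C, 1 h; AcOH quench
Reagents that add atoms: none
Why: Aldol addition to the open hydroxy-aldehyde form of the lactol (excess enolate absorbs the two OH protons): Felkin–Anh attack anti to the ring carbon C7 sets 12S, with 11-Me and 12-OH syn.

Step 10
Reactants: 20 aldol adduct
Product: 21 12-O-acetate of 20
Conditions: Ac2O (1.2 equiv), pyridine, CH2Cl2, 0 °C
Reagents that add atoms: acetic anhydride CC(=O)OC(C)=O
Why: Chemoselective acylation: the acyclic 12-OH reacts, while the ring 6-OH (flanked by two methine carbons) and the tertiary 9-OH stay free; no DMAP, to avoid β-elimination of the β-acetoxy ketone.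

Step 11
Reactants: 21 12-O-acetate of 20
Product: 22 ring-expanded bis-enone ((1R,4S,5R,6R,7S,11S,12S)-12-acetoxy-6-hydroxy-9,14-dioxo hydroazulene with 10-methylidene, Δ2 and Δ15(16))
Conditions: [(ArO)3PAu(NCMe)]SbF6 (5 mol%, Ar = 2,4-tBu2C6H3), 2,6-di-tert-butylpyridine (5 mol%), 4 Å MS, dry CH2Cl2, 0 → 23 °C
Reagents that add atoms: none
Why: Proposed new method: cationic Au(I)-catalysed semipinacol ring expansion of an unstrained tertiary 1-ethynylcyclohexanol (six → seven); η2-coordination of LAu+ makes the internal alkyne carbon C10 electrophilic, the C9–C1 bond (secondary carbon, higher migratory aptitude than C8) shifts to C10 anti to gold while the hydroxyl forms the C9 oxocarbenium, and its proton protodeaurates the vinyl-gold at C18, giving the 2-methylene cycloheptanone with retention at C1 so the trans ring fusion is kept; the driving force is alkyne-to-enone conversion plus relief of the strained trans cyclopentene/cyclohexane fusion, and Meyer–Schuster and Rupe pathways are held back by water-free conditions, a non-nucleophilic counter-ion, an electron-poor phosphite ligand and a hindered base as proton shuttle; the closest known reaction type is the strain-driven Au(I) ring expansion of 1-alkynyl cyclopropanols and cyclobutanols (semipinacol/Tiffeneau–Demjanov family), which has not been shown on an unstrained six-membered carbinol.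

Step 12
Reactants: 22 ring-expanded bis-enone
Product: 23 target CNP0151410.1 (1R,4S,5R,6R,7S,9R,11S,12S,14R)
Conditions: (S)-Me-CBS oxazaborolidine (0.5 equiv), catecholborane (5 equiv), toluene, −78 °C; MeOH quench, pH 7 work-up
Reagents that add atoms: none
Why: Corey–Bakshi–Shibata reduction of both enone carbonyls: with the alkenyl group (C10=C18 and isopropenyl) as the large substituent, the (S)-catalyst delivers hydride in the same sense at each, giving 9R (9β-OH) and 14R (syn to 12-OAc) under catalyst control; 1,2-reduction outruns conjugate reduction at −78 °C and the acetate survives.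

## Compound list

1 | phenol | Oc1ccccc1 | starting material
2 | 4-methoxyphenol | COc1ccc(O)cc1 | intermediate
3 | 4,4-dimethoxycyclohexa-2,5-dien-1-one | COC1(OC)C=CC(=O)C=C1 | intermediate
4 | potassium vinyltrifluoroborate | [K+].C=C[B-](F)(F)F | starting material
5 | (S)-4,4-dimethoxy-5-vinylcyclohex-2-en-1-one | COC1(OC)C=CC(=O)C[C@H]1C=C | intermediate
6 | (E)-but-2-en-1-yl acetate | C/C=C/COC(C)=O | starting material
7 | lithium dienolate of 5 (C5=C6–OLi) | [Li]OC1=C[C@@H](C=C)C(OC)(OC)C=C1 | intermediate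
8 | (5R,6R)-6-[(2S)-but-3-en-2-yl]-4,4-dimethoxy-5-vinylcyclohex-2-en-1-one | C=C[C@@H]1[C@@H]([C@@H](C)C=C)C(=O)C=CC1(OC)OC | intermediate
9 | (3S,3aR,7aR)-7,7-dimethoxy-3-methyl-3,3a,7,7a-tetrahydro-4H-inden-4-one | COC1(OC)C=CC(=O)[C@@H]2[C@@H](C)C=C[C@@H]12 | intermediate
10 | allylic alcohol ketal (6α-OH, C9 dimethyl ketal) | COC1(OC)C=C[C@@H](O)[C@@H]2[C@@H](C)C=C[C@@H]12 | intermediate
11 | (1S,3aR,7R,7aR)-7-hydroxy-1-methyl-1,3a,7,7a-tetrahydro-4H-inden-4-one | O=C1C=C[C@@H](O)[C@@H]2[C@@H](C)C=C[C@@H]12 | intermediate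
12 | ethyl prop-1-enyl ether (E/Z) | CCOC=CC | starting material
13 | bromoacetal of 11 (6-O–CH(OEt)–CHBr–CH3) | O=C1C=C[C@@H](OC(OCC)C(C)Br)[C@@H]2[C@@H](C)C=C[C@@H]12 | intermediate
14 | tricyclic keto acetal (cis-fused 2-ethoxy-3-methyl-THF across C6–C7, 11S, C9 ketone) | O=C1C[C@H]2[C@H](C)C(OCC)O[C@H]2[C@@H]3[C@@H](C)C=C[C@@H]13 | intermediate
15 | ethynylmagnesium bromide | C#C[Mg]Br | starting material
16 | propargylic alcohol acetal (9β-ethynyl, 9α-OH, C12 ethyl acetal) | C#C[C@]1(O)C[C@H]2[C@H](C)C(OCC)O[C@H]2[C@@H]3[C@@H](C)C=C[C@@H]13 | intermediate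
17 | lactol (as 16, OH in place of OEt at C12) | C#C[C@]1(O)C[C@H]2[C@H](C)C(O)O[C@H]2[C@@H]3[C@@H](C)C=C[C@@H]13 | intermediate
18 | 3-methylbut-3-en-2-one | CC(=O)C(C)=C | starting material
19 | lithium enolate of 18 | [Li]OC(=C)C(C)=C | intermediate
20 | aldol adduct (6α,9α,12S-triol, 9β-ethynyl, 14-ketone) | C=C(C)C(=O)C[C@H](O)[C@@H](C)[C@@H]1C[C@@](O)(C#C)[C@@H]2C=C[C@H](C)[C@H]2[C@@H]1O | intermediate
21 | 12-O-acetate of 20 | C=C(C)C(=O)C[C@H](OC(C)=O)[C@@H](C)[C@@H]1C[C@@](O)(C#C)[C@@H]2C=C[C@H](C)[C@H]2[C@@H]1O | intermediate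
22 | ring-expanded bis-enone (9,14-diketone of the target) | C=C(C)C(=O)C[C@H](OC(C)=O)[C@@H](C)[C@@H]1CC(=O)C(=C)[C@@H]2C=C[C@H](C)[C@H]2[C@@H]1O | intermediate
23 | CNP0151410.1 | C=C(C)[C@H](O)C[C@H](OC(C)=O)[C@@H](C)[C@@H]1C[C@@H](O)C(=C)[C@@H]2C=C[C@H](C)[C@H]2[C@@H]1O | target

## Step count and risks

Total step count: 12. Longest linear sequence: 12 (all fragments are bought).

Three steps most likely to fail:

**Step 11 (new gold-catalysed ring expansion).** Risks are Meyer–Schuster/Rupe rearrangement, C8 instead of C1 migration, and attack of the free 6-OH or the cyclopentene on the activated alkyne. The fallback uses known chemistry, sets out from 21 and comes back at 22. Semihydrogenation of the alkyne (H2, Lindlar catalyst, quinoline) gives vinyl carbinol F1. Hydroxyl-directed epoxidation (VO(acac)2, t-BuOOH) gives epoxy alcohol F2. The Lewis-acid semipinacol rearrangement of 2,3-epoxy alcohols (ZnBr2, CH2Cl2, −40 °C; C1 shifts to the epoxide carbon with ring expansion) gives hydroxymethyl ketone F3. MsCl/Et3N gives mesylate F4 (not isolated), which DBU eliminates to 22.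

**Step 3 (Ir-catalysed branched crotylation of a cross-conjugated lithium dienolate).** Risks are linear product, double allylation and low control at C4. The fallback sets out from 5 and comes back at 8. Aldol reaction of dienolate 7 with acetaldehyde gives aldol adduct F5. MsCl/Et3N gives mesylate F6 (not isolated), and DBU gives (E)-ethylidene dienone F7. Conjugate addition of a vinyl cuprate (CH2=CHMgBr, CuI, TMSCl, THF, −78 °C) to the exocyclic enone occurs anti to the C1 vinyl group, which A(1,3) strain holds axial; this sets C4, and protonation gives the trans ketone 8.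

**Step 9 (aldol on a free lactol with two further acidic OH groups).** Risks are incomplete lactol opening, modest Felkin selectivity and enolate self-condensation. The fallback sets out from 16 (isolated by neutral work-up in step 8) and comes back at 21; it also removes the selectivity question of step 10. Propane-1,3-dithiol with Zn(OTf)2 opens the acetal to dithiane diol F8. TESOTf/2,6-lutidine gives bis-TES ether F9. MeI, CaCO3 in aqueous MeCN gives aldehyde F10. Mukaiyama aldol with silyl dienol ether F11 (from 18, LDA, TMSCl) and BF3·OEt2 at −78 °C (Felkin control) gives protected aldol F12. Ac2O/DMAP gives protected acetate F13, and HF·pyridine removes both silyl groups to give 21.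

Further compounds
F1 | step 11 | vinyl carbinol (21 with vinyl in place of ethynyl) | C=C(C)C(=O)C[C@H](OC(C)=O)[C@@H](C)[C@@H]1C[C@@](O)(C=C)[C@@H]2C=C[C@H](C)[C@H]2[C@@H]1O
F2 | step 11 | epoxy alcohol (oxiranyl carbinol at C9) | C=C(C)C(=O)C[C@H](OC(C)=O)[C@@H](C)[C@@H]1C[C@@](O)(C3CO3)[C@@H]2C=C[C@H](C)[C@H]2[C@@H]1O
F3 | step 11 | hydroxymethyl ketone (10-CH2OH, 9-oxo, seven-membered ring) | C=C(C)C(=O)C[C@H](OC(C)=O)[C@@H](C)[C@@H]1CC(=O)C(CO)[C@@H]2C=C[C@H](C)[C@H]2[C@@H]1O
F4 | step 11 | mesylate of F3 | C=C(C)C(=O)C[C@H](OC(C)=O)[C@@H](C)[C@@H]1CC(=O)C(COS(C)(=O)=O)[C@@H]2C=C[C@H](C)[C@H]2[C@@H]1O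
F5 | step 3 | aldol adduct (6-(1-hydroxyethyl) derivative of 5) | COC1(OC)C=CC(=O)C(C(C)O)[C@H]1C=C
F6 | step 3 | mesylate of F5 | COC1(OC)C=CC(=O)C(C(C)OS(C)(=O)=O)[C@H]1C=C
F7 | step 3 | (E)-ethylidene dienone ((R)-6-ethylidene-4,4-dimethoxy-5-vinylcyclohex-2-en-1-one) | COC1(OC)C=CC(=O)/C(=C/C)[C@H]1C=C
F8 | step 9 | dithiane diol (C12 as 1,3-dithiane, free 6-OH and 9-OH) | C1(SCCCS1)[C@@H](C)[C@@H]2C[C@@](O)(C#C)[C@@H]3C=C[C@H](C)[C@H]3[C@@H]2O
F9 | step 9 | bis-TES ether of F8 | C1(SCCCS1)[C@@H](C)[C@@H]2C[C@@](O[Si](CC)(CC)CC)(C#C)[C@@H]3C=C[C@H](C)[C@H]3[C@@H]2O[Si](CC)(CC)CC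
F10 | step 9 | aldehyde (C12 CHO, 6,9-bis-OTES) | O=C[C@@H](C)[C@@H]1C[C@@](O[Si](CC)(CC)CC)(C#C)[C@@H]2C=C[C@H](C)[C@H]2[C@@H]1O[Si](CC)(CC)CC
F11 | step 9 | silyl dienol ether (2-(trimethylsilyloxy)-3-methylbuta-1,3-diene) | C=C(C)C(=C)O[Si](C)(C)C
F12 | step 9 | protected aldol (12S-OH, 14-ketone, 6,9-bis-OTES) | C=C(C)C(=O)C[C@H](O)[C@@H](C)[C@@H]1C[C@@](O[Si](CC)(CC)CC)(C#C)[C@@H]2C=C[C@H](C)[C@H]2[C@@H]1O[Si](CC)(CC)CC
F13 | step 9 | protected acetate (12-OAc, 6,9-bis-OTES) | C=C(C)C(=O)C[C@H](OC(C)=O)[C@@H](C)[C@@H]1C[C@@](O[Si](CC)(CC)CC)(C#C)[C@@H]2C=C[C@H](C)[C@H]2[C@@H]1O[Si](CC)(CC)CC
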